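All runs were generated by integration with made-up constants, noise included.

Time came first: I had to name the best moment, up to 6.0 h, for the complex with three exchanged in a new flask.

| flask | starting complex | gas | remark | time |
|---|---|---|---|---|
| eta | 17 mM | 3.6 mM (held) | run made earlier |  |
| epsilon | 26 mM | 3.6 mM (held) | run made earlier |  |
| flask | 12 mM | 3.6 mM (held) |  | 6.0 h |

- eta (time / h: complex with three exchanged / %, starting complex / %): 0.250: 26, 58; 0.333: 31, 51; 0.667: 39, 38; 1.00: 45, 28; 1.33: 40, 22; 2.50: 24, 7; 4.00: 12, 4
- epsilon (time / h: complex with three exchanged / %, starting complex / %): 0.250: 21, 65; 0.333: 22, 62; 0.667: 34, 49; 1.00: 33, 34; 1.33: 29, 30; 2.50: 16, 17; 4.00: 8, 6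

(standard deviation of a reading: 2 percentage points)

- the best time, 6.0 h at the latest, for complex with three exchanged
- the amount of complex with three exchanged, in percent of the starting complex charged, at that time
- earliest time at which at least nineteen twentieths of that best amount are there
- latest time at which they still are

- at the start none of incoming ligand is dissolved
- reactions considered so far: starting complex + incoming ligand <-> leaving ligand + complex with one exchanged; complex with one exchanged + incoming ligand <-> leaving ligand + complex with two exchanged; complex with two exchanged + incoming ligand <-> leaving ligand + complex with three exchanged; gas <-> incoming ligand; complex with two exchanged -> side product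

By hand, time looked harmless. In the eta run the complex with three exchanged was read highest at 1.00 h and in the epsilon run at 0.667 h, and by 4.00 h it had sunk to 12% and 8%. Since the limit lies beyond those readings, I expected it to play no part in the best. The gas stood at 3.6 mM in both runs and in the flask, so the runs gave no comparison for it.

That left the charge c of starting complex. A single top carries the scatter, so I took P, the mean of the readings from 0.667 h to 1.33 h: 41.3% in the eta run and 32.0% in the epsilon run. In common logarithms:

n = 0.111 / 0.185 = 0.602

So n, read off scattered readings, is the charge exponent, the decades lost in P per decade gained in c with the gas held. From the eta run down to the flask, c falls by 0.151 decades: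

log P rises by 0.0911, a factor 1.23, so P = 51.0%

I took this P as my estimate of the best amount in the flask.

The forecast put the best at 48% at 0.85 h, in a window from 0.6 h to 1.12 h, saying “Lower concentration therefore helps”; its best lay below my estimate of 51.0%.

The flask gave 48.7% at 0.946 h, with the window from 0.638 h to 1.36 h.

    starting complex + incoming ligand ⇌ leaving ligand + complex with one exchanged (K = 1.21, k = 2.98 M⁻¹ s⁻¹)
    complex with one exchanged + incoming ligand ⇌ leaving ligand + complex with two exchanged (K = 160, k = 0.662 M⁻¹ s⁻¹)
    complex with two exchanged + incoming ligand ⇌ leaving ligand + complex with three exchanged (K = 79.3, k = 5.37 M⁻¹ s⁻¹)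
    gas ⇌ incoming ligand, rate k4*(csat - [incoming ligand]) (kL = 0.0269 s⁻¹)
    complex with two exchanged → side product (k = 0.00189 s⁻¹)

Without the scatter, the eta run's best up to its last reading was 40.9%; changing the time allowed alone left 40.9%, and changing the charge alone gave 48.7%. I then carried n from the flask to its neighbour with 48 mM of starting complex, 0.602 decades up:

best = 48.7% × 0.434 = 21.1%

The neighbour flask gave 21.2%.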